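**Strategy.** The acylphloroglucinol ring is not acylated but grown from a four-membered ring. The benzene carbons C1′ (bearing the chain), C2′ (O), C6′ (O) and C5′ (H) map onto a squarate-derived 4-chlorocyclobutenone, and C4′ (O) with C3′ (H) onto a 1-alkoxyvinylstannane. One operation (Stille coupling, 4π ring opening, 6π closure) forms C5′–C4′ and C3′–C2′ and delivers the phenol with all three oxygens in place. The precursor is a 2-alkynyl-3-isopropoxy-4-chlorocyclobutenone whose alkyne masks the C1 ketone and carries the (S)-C13 silyl ether. Both ring ethers are isopropyl so that BCl3 alone unmasks the phenols.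

Key step: step 8

Remarks on the chemistry:
- Arene atoms are C1′–C6′ (C1′ bears the chain); chain atoms are C1–C16 (C1 is the carbonyl carbon, C13 the carbinol).
- The sp3 ring carbon of the four-membered intermediates forms as a mixture of epimers and is left undefined in the SMILES, because it ends as an aromatic carbon.
- The alkoxy group of the vinylstannane is isopropyl instead of ethyl. This is a spectator change: an ethyl ether para to the ketone would need BBr3, which threatens the C13 carbinol.
- The target and the key-step structures were re-derived and are consistent: a C16 chain, (S) at C13, set by (S)-1,2-epoxypentane.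

Step 1
Reactants: 1 undec-1-yne; 2 (S)-1,2-epoxypentane
Product: 4 (S)-hexadec-6-yn-4-ol, via undec-1-yn-1-yllithium 3 (not isolated)
Conditions: nBuLi, THF, −78 °C; BF3·OEt2; then 2, −78 °C; aq. NH4Cl
Reagents that add atoms: none
Why: Yamaguchi–Hirao alkynylation, in which the BF3-activated epoxide is opened by the lithium acetylide in an SN2 reaction at the unsubstituted carbon, so the C–O bond of the stereocentre is never broken and the (S) configuration of 2 is carried into C4 of 4.

Step 2
Reactants: 4 (S)-hexadec-6-yn-4-ol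
Product: 5 (S)-hexadec-15-yn-4-ol
Conditions: KH, H2N(CH2)3NH2, 0 °C to rt; then H2O
Reagents that add atoms: none
Why: Alkyne zipper isomerisation, in which potassium 3-aminopropylamide moves the triple bond along the unbranched chain by repeated propargyl–allenyl proton shifts until the terminal acetylide, the thermodynamic sink, is formed, while the carbinol carbon, held as its alkoxide, blocks migration in the other direction and keeps the (S) configuration.

Step 3
Reactants: 5 (S)-hexadec-15-yn-4-ol
Product: 6 (S)-tert-butyl(hexadec-15-yn-4-yloxy)dimethylsilane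
Conditions: TBSCl, imidazole, DMF, rt
Reagents that add atoms: tert-butyldimethylsilyl chloride, CC(C)(C)[Si](C)(C)Cl
Why: Imidazole-promoted silylation of a secondary alcohol, giving a silyl ether that should withstand the organolithium, hydride, chlorination and palladium steps and that leaves the stereocentre untouched.

Step 4
Reactants: 6 (S)-tert-butyl(hexadec-15-yn-4-yloxy)dimethylsilane; 7 diisopropyl squarate
Product: 11 3-[(S)-13-(tert-butyldimethylsilyloxy)hexadec-1-yn-1-yl]-4-isopropoxycyclobut-3-ene-1,2-dione, via lithium acetylide 8 (not isolated), via lithium alkoxide adduct 9 (not isolated), via trifluoroacetate 10 (not isolated)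
Conditions: nBuLi, THF, −78 °C; then 7, −78 °C; (CF3CO)2O, −78 °C; aq. NaHCO3, to rt
Reagents that add atoms: water, O
Why: Squarate addition–rearrangement, in which the acetylide adds 1,2 to one carbonyl of the symmetrical squarate, trifluoroacetylation turns the tertiary alkoxide into a leaving group whose departure is assisted by the vinylogous isopropoxy group, and water hydrolyses the resulting oxocarbenium carbon with loss of propan-2-ol; this non-protic trigger should spare the silyl ether.

Step 5
Reactants: 11 3-[(S)-13-(tert-butyldimethylsilyloxy)hexadec-1-yn-1-yl]-4-isopropoxycyclobut-3-ene-1,2-dione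
Product: 12 4-hydroxy-3-isopropoxy-2-[(S)-13-(tert-butyldimethylsilyloxy)hexadec-1-yn-1-yl]cyclobut-2-en-1-one
Conditions: LiAlH(OtBu)3, THF, −78 to −40 °C; aq. NH4Cl
Reagents that add atoms: none
Why: Regioselective 1,2-reduction by a bulky alkoxyaluminium hydride, which should attack the ketone-like carbonyl next to the isopropoxy-bearing carbon and leave the vinylogous-ester carbonyl next to the alkynyl-bearing carbon, thereby fixing where the ring oxygens end up; the new carbinol carbon forms as an inconsequential mixture of epimers.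

Step 6
Reactants: 12 4-hydroxy-3-isopropoxy-2-[(S)-13-(tert-butyldimethylsilyloxy)hexadec-1-yn-1-yl]cyclobut-2-en-1-one
Product: 13 4-chloro-3-isopropoxy-2-[(S)-13-(tert-butyldimethylsilyloxy)hexadec-1-yn-1-yl]cyclobut-2-en-1-one
Conditions: PPh3, NCS, CH2Cl2, −20 °C to rt
Reagents that add atoms: N-chlorosuccinimide, O=C1CCC(=O)N1Cl
Why: Appel-type deoxychlorination, in which the hydroxyl is activated as an oxyphosphonium group and displaced by chloride at a carbon that is both allylic and alpha to the ketone, under neutral conditions that avoid acid-induced rearrangement of the hydroxycyclobutenone and spare the silyl ether.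

Step 7
Reactants: 14 isopropyl vinyl ether
Product: 16 tributyl(1-isopropoxyvinyl)stannane, via 1-isopropoxyvinyllithium 15 (not isolated)
Conditions: tBuLi, THF, −78 to 0 °C; Bu3SnCl, −78 °C to rt
Reagents that add atoms: tributyltin chloride, CCCC[Sn](Cl)(CCCC)CCCC
Why: Alpha-lithiation of an alkyl vinyl ether (deprotonation of the vinylic C–H next to oxygen) followed by stannylation at carbon, the standard entry to 1-alkoxyvinylstannanes.

Step 8
Reactants: 13 4-chloro-3-isopropoxy-2-[(S)-13-(tert-butyldimethylsilyloxy)hexadec-1-yn-1-yl]cyclobut-2-en-1-one; 16 tributyl(1-isopropoxyvinyl)stannane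
Product: 20 2-[(S)-13-(tert-butyldimethylsilyloxy)hexadec-1-yn-1-yl]-3,5-diisopropoxyphenol, via vinylcyclobutenone 17 (not isolated), via dienylketene 18 (not isolated), via cyclohexadienone 19 (not isolated)
Conditions: Pd2(dba)3 (cat.), tri(2-furyl)phosphine, 1,4-dioxane, 50 °C then 100 °C
Reagents that add atoms: none
Why: Zerovalent palladium should insert into the allylic, alpha-keto C4–Cl bond of 13, the 1-isopropoxyvinyl group is transferred from tin and reductive elimination at C4 gives vinylcyclobutenone 17; on heating, conrotatory 4π opening of the C1–C4 bond gives dienylketene 18, 6π-electrocyclisation joins the ketene carbon to the vinyl CH2 to give cyclohexadienone 19, and enolisation aromatises it to phenol 20. The closest known reaction type is the Stille coupling of 4-chlorocyclobutenones with alkenylstannanes with thermal ring expansion to phenols in the same flask. The one ring formed, the benzene ring, is closed by a thermal disrotatory 6π-electrocyclisation (bond C3′–C2′) after the cross-coupling has made bond C5′–C4′. No stereocentre is created, and the C4 epimers of 13 converge because C4 becomes the aromatic carbon C5′. The step needs regiocontrol: coupling must occur at C4 and not at C2 of the allyl-palladium intermediate, which the alkynyl substituent at C2 should secure, and the oxygen pattern is already fixed by which squarate carbonyl was reduced in step 5. Ring opening is reversible, so the ketene isomer with the vinyl group cis to the ketene carbon is drained by cyclisation, while the alkyne and the silyl ether are spectators.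

Step 9
Reactants: 20 2-[(S)-13-(tert-butyldimethylsilyloxy)hexadec-1-yn-1-yl]-3,5-diisopropoxyphenol
Product: 21 (S)-13-hydroxy-1-(2-hydroxy-4,6-diisopropoxyphenyl)hexadecan-1-one
Conditions: TsOH·H2O, EtOH/H2O, 70 °C
Reagents that add atoms: water, O
Why: Brønsted-acid Markovnikov hydration of an electron-rich arylalkyne, in which protonation at C2 gives a vinyl cation at C1 stabilised by the ortho and para oxygens, water adds at C1 and the enol tautomerises to the aryl ketone; the ortho hydroxyl cannot reach C1, so no benzofuran is expected, and the same acid solvolyses the silyl ether without touching the C13 stereocentre.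

Step 10
Reactants: 21 (S)-13-hydroxy-1-(2-hydroxy-4,6-diisopropoxyphenyl)hexadecan-1-one
Product: 22 (S)-13-hydroxy-1-(2,4,6-trihydroxyphenyl)hexadecan-1-one
Conditions: BCl3, CH2Cl2, −78 °C to rt; then MeOH; aq. NaHCO3
Reagents that add atoms: none
Why: Lewis-acid dealkylation of aryl isopropyl ethers, in which BCl3 coordinates each ether oxygen (the 6′ one helped by chelation to the ketone) and the isopropyl group leaves as 2-chloropropane, while the C13 hydroxyl is only held as a borate that methanol releases with its configuration intact.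

**Compound list**

1 | undec-1-yne | CCCCCCCCCC#C | starting material
2 | (S)-1,2-epoxypentane | CCC[C@H]1CO1 | starting material
3 | undec-1-yn-1-yllithium (not isolated) | CCCCCCCCCC#C[Li] | intermediate
4 | (S)-hexadec-6-yn-4-ol | CCC[C@H](O)CC#CCCCCCCCCC | intermediate
5 | (S)-hexadec-15-yn-4-ol | CCC[C@H](O)CCCCCCCCCCC#C | intermediate
6 | (S)-tert-butyl(hexadec-15-yn-4-yloxy)dimethylsilane | CCC[C@H](O[Si](C)(C)C(C)(C)C)CCCCCCCCCCC#C | intermediate
7 | diisopropyl squarate (3,4-diisopropoxycyclobut-3-ene-1,2-dione) | CC(C)OC1=C(OC(C)C)C(=O)C1=O | starting material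
8 | lithium acetylide of 6, [(S)-13-(tert-butyldimethylsilyloxy)hexadec-1-yn-1-yl]lithium (not isolated) | CCC[C@H](O[Si](C)(C)C(C)(C)C)CCCCCCCCCCC#C[Li] | intermediate
9 | lithium 1-[(S)-13-(tert-butyldimethylsilyloxy)hexadec-1-yn-1-yl]-2,3-diisopropoxy-4-oxocyclobut-2-en-1-olate, ring carbinol carbon as epimer mixture (not isolated) | CCC[C@H](O[Si](C)(C)C(C)(C)C)CCCCCCCCCCC#CC1([O-])C(OC(C)C)=C(OC(C)C)C1=O.[Li+] | intermediate
10 | 1-[(S)-13-(tert-butyldimethylsilyloxy)hexadec-1-yn-1-yl]-2,3-diisopropoxy-4-oxocyclobut-2-en-1-yl trifluoroacetate, epimer mixture (not isolated) | CCC[C@H](O[Si](C)(C)C(C)(C)C)CCCCCCCCCCC#CC1(OC(=O)C(F)(F)F)C(OC(C)C)=C(OC(C)C)C1=O | intermediate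
11 | 3-[(S)-13-(tert-butyldimethylsilyloxy)hexadec-1-yn-1-yl]-4-isopropoxycyclobut-3-ene-1,2-dione | CCC[C@H](O[Si](C)(C)C(C)(C)C)CCCCCCCCCCC#CC1=C(OC(C)C)C(=O)C1=O | intermediate
12 | 4-hydroxy-3-isopropoxy-2-[(S)-13-(tert-butyldimethylsilyloxy)hexadec-1-yn-1-yl]cyclobut-2-en-1-one, C4 epimer mixture | CCC[C@H](O[Si](C)(C)C(C)(C)C)CCCCCCCCCCC#CC1=C(OC(C)C)C(O)C1=O | intermediate
13 | 4-chloro-3-isopropoxy-2-[(S)-13-(tert-butyldimethylsilyloxy)hexadec-1-yn-1-yl]cyclobut-2-en-1-one, C4 epimer mixture | CCC[C@H](O[Si](C)(C)C(C)(C)C)CCCCCCCCCCC#CC1=C(OC(C)C)C(Cl)C1=O | intermediate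
14 | isopropyl vinyl ether | C=COC(C)C | starting material
15 | 1-isopropoxyvinyllithium (not isolated) | [Li]C(=C)OC(C)C | intermediate
16 | tributyl(1-isopropoxyvinyl)stannane | CCCC[Sn](CCCC)(CCCC)C(=C)OC(C)C | intermediate
17 | 3-isopropoxy-4-(1-isopropoxyvinyl)-2-[(S)-13-(tert-butyldimethylsilyloxy)hexadec-1-yn-1-yl]cyclobut-2-en-1-one, C4 epimer mixture (not isolated) | CCC[C@H](O[Si](C)(C)C(C)(C)C)CCCCCCCCCCC#CC1=C(OC(C)C)C(C(=C)OC(C)C)C1=O | intermediate
18 | dienylketene, 2-[(S)-13-(tert-butyldimethylsilyloxy)hexadec-1-yn-1-yl]-3,5-diisopropoxyhexa-1,3,5-trien-1-one with the vinyl group cis to the ketene carbon (not isolated) | CCC[C@H](O[Si](C)(C)C(C)(C)C)CCCCCCCCCCC#CC(=C=O)/C(OC(C)C)=C\C(=C)OC(C)C | intermediate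
19 | 2-[(S)-13-(tert-butyldimethylsilyloxy)hexadec-1-yn-1-yl]-3,5-diisopropoxycyclohexa-2,4-dien-1-one (not isolated) | CCC[C@H](O[Si](C)(C)C(C)(C)C)CCCCCCCCCCC#CC1=C(OC(C)C)C=C(OC(C)C)CC1=O | intermediate
20 | 2-[(S)-13-(tert-butyldimethylsilyloxy)hexadec-1-yn-1-yl]-3,5-diisopropoxyphenol | CCC[C@H](O[Si](C)(C)C(C)(C)C)CCCCCCCCCCC#Cc1c(O)cc(OC(C)C)cc1OC(C)C | intermediate
21 | (S)-13-hydroxy-1-(2-hydroxy-4,6-diisopropoxyphenyl)hexadecan-1-one | CCC[C@H](O)CCCCCCCCCCCC(=O)c1c(O)cc(OC(C)C)cc1OC(C)C | intermediate
22 | (S)-13-hydroxy-1-(2,4,6-trihydroxyphenyl)hexadecan-1-one | CCC[C@H](O)CCCCCCCCCCCC(=O)c1c(O)cc(O)cc1O | target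

**Totals**

Total step count: 10 (nine in the main line, one for the stannane).
Longest linear sequence: 9 steps (steps 1–6, then 8–10) from undec-1-yne and (S)-1,2-epoxypentane.

**Steps most likely to fail**

1. Step 8. The cross-coupling may stall at oxidative addition or transmetallation so that the chloride decomposes, or palladium may cyclise the freshly formed ortho-alkynylphenol onto its alkyne. The fallback abandons ring construction and sets out from alkyne 6. Sonogashira coupling (PdCl2(PPh3)2, CuI, Et3N, 60 °C) with 2-iodo-1,3,5-tris(benzyloxy)benzene F1, obtained from commercial 1,3,5-tris(benzyloxy)benzene and N-iodosuccinimide, should give (S)-tert-butyl{[16-(2,4,6-tris(benzyloxy)phenyl)hexadec-15-yn-4-yl]oxy}dimethylsilane F2. Hydration under the conditions of step 9 should give (S)-13-hydroxy-1-[2,4,6-tris(benzyloxy)phenyl]hexadecan-1-one F3. Hydrogenolysis of the three benzyl ethers (H2, Pd/C, EtOAc) comes back to the route at target 22.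

2. Step 9. The free ortho hydroxyl may add to the activated alkyne (cycloisomerisation to a benzofuran) instead of water adding at C1, or desilylation may lag behind hydration. The fallback sets out from phenol 20 and turns the hydroxyl into a directing group. Acetylation (Ac2O, pyridine, DMAP) should give 2-[(S)-13-(tert-butyldimethylsilyloxy)hexadec-1-yn-1-yl]-3,5-diisopropoxyphenyl acetate F4. Gold-catalysed hydration (Ph3PAuNTf2, dioxane/H2O, 60 °C), in which the acetate carbonyl delivers oxygen to C1 through a six-membered acyloxonium, should give 2-[(S)-13-(tert-butyldimethylsilyloxy)hexadecanoyl]-3,5-diisopropoxyphenyl acetate F5. Methanolic HCl then removes the acetate and the silyl ether and comes back to the route at 21.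

3. Step 10. Cleavage of the 4′-isopropyl ether may stay incomplete because this oxygen is deactivated by conjugation with the boron-chelated ketone, and forcing it may substitute the borate-activated C13 carbinol by chloride. The fallback sets out from 21 and masks the carbinol as an ester before a stronger Lewis acid is used. Acetylation (Ac2O, pyridine, DMAP) should give (S)-16-(2-acetoxy-4,6-diisopropoxyphenyl)-16-oxohexadecan-4-yl acetate F6. BBr3 (CH2Cl2, −78 to 0 °C) should cleave both isopropyl ethers to give (S)-16-(2-acetoxy-4,6-dihydroxyphenyl)-16-oxohexadecan-4-yl acetate F7. Methanolic HCl removes both acetates and comes back to the route at target 22.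

**Further compounds**

F1 | step 8 | 2-iodo-1,3,5-tris(benzyloxy)benzene | Ic1c(OCc2ccccc2)cc(OCc2ccccc2)cc1OCc1ccccc1
F2 | step 8 | (S)-tert-butyl{[16-(2,4,6-tris(benzyloxy)phenyl)hexadec-15-yn-4-yl]oxy}dimethylsilane | CCC[C@H](O[Si](C)(C)C(C)(C)C)CCCCCCCCCCC#Cc1c(OCc2ccccc2)cc(OCc2ccccc2)cc1OCc1ccccc1
F3 | step 8 | (S)-13-hydroxy-1-[2,4,6-tris(benzyloxy)phenyl]hexadecan-1-one | CCC[C@H](O)CCCCCCCCCCCC(=O)c1c(OCc2ccccc2)cc(OCc2ccccc2)cc1OCc1ccccc1
F4 | step 9 | 2-[(S)-13-(tert-butyldimethylsilyloxy)hexadec-1-yn-1-yl]-3,5-diisopropoxyphenyl acetate | CCC[C@H](O[Si](C)(C)C(C)(C)C)CCCCCCCCCCC#Cc1c(OC(C)=O)cc(OC(C)C)cc1OC(C)C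
F5 | step 9 | 2-[(S)-13-(tert-butyldimethylsilyloxy)hexadecanoyl]-3,5-diisopropoxyphenyl acetate | CCC[C@H](O[Si](C)(C)C(C)(C)C)CCCCCCCCCCCC(=O)c1c(OC(C)=O)cc(OC(C)C)cc1OC(C)C
F6 | step 10 | (S)-16-(2-acetoxy-4,6-diisopropoxyphenyl)-16-oxohexadecan-4-yl acetate | CCC[C@H](OC(C)=O)CCCCCCCCCCCC(=O)c1c(OC(C)=O)cc(OC(C)C)cc1OC(C)C
F7 | step 10 | (S)-16-(2-acetoxy-4,6-dihydroxyphenyl)-16-oxohexadecan-4-yl acetate | CCC[C@H](OC(C)=O)CCCCCCCCCCCC(=O)c1c(OC(C)=O)cc(O)cc1O
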